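**Plan**

Ring numbering: C1 (acyloxy carbon), C2, C3=C4 (methyl on C4), C5 (bearing C7H2–OAr), C6 (CMe2). The retrosynthesis cuts, in order, the aryl ether O–C7, the C5–H/C7–O pair (back to an exocyclic C5=C7 alkene), the ring bond C4–C5, the ester C–O, and last C1–C6 together with C5–B.
Enabling feature: the array O–C1–C6(CH3)2–C5–C7 of the cyclohexene ring is a reverse-prenylated carbinol. C1 maps onto an aldehyde carbon, and C6, C5 and C7 onto the dimethyl terminus, central carbon and CH2 terminus of 1,1-dimethylallene, with boron on C5 matched to a (Z)-alkenyl iodide at C3=C4.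
Forward: a Z-selective iodo-Wittig reaction leads to (Z)-4-iodopent-3-enal; a copper-catalysed union with the allene and B2pin2 joins the whole acyclic chain; after acylation the only ring (the cyclohexene) closes by intramolecular Suzuki–Miyaura coupling; hydroboration and Mitsunobu etherification finish.
Stereochemistry: C1 (R) from the chiral copper catalyst; C5 (S) from substrate-controlled hydroboration anti to the C1 acyloxy face; the ester's 2R centre from (R)-2-methylbutanoic acid; the Z-alkenyl iodide from the Wittig step.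

Key step: step 4

Assumption: compounds 1, 2, 9, 10, 13 and 18 are purchased, and the antipode of the bisphosphine that delivers the 4R alcohol is to be assigned on the first run (Mosher ester analysis); the conditions name the ligand without fixing that antipode.

Step 1
Reactants: 1 3-[(tert-butyldimethylsilyl)oxy]propanal; 2 ethyltriphenylphosphonium iodide
Product: 6 (Z)-tert-butyl[(4-iodopent-3-en-1-yl)oxy]dimethylsilane, via ethylidenetriphenylphosphorane 3 (not isolated), via (1-iodoethyl)triphenylphosphonium iodide 4 (not isolated), via (1-iodoethylidene)triphenylphosphorane 5 (not isolated)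
Conditions: n-BuLi, THF, 0 °C → rt; I2, THF, −78 °C; NaHMDS, −20 °C; then 1, −78 → −20 °C
Reagents that add atoms: iodine, II
Why: Stork–Zhao-type α-iodoalkylidene Wittig olefination, in which the non-stabilised iodo ylide 5 adds to the unhindered aldehyde under kinetic control via a cis-oxaphosphetane and should give the 2-iodoalk-2-ene with iodine cis to the chain (Z), the geometry the later ring closure needs.

Step 2
Reactants: 6 (Z)-tert-butyl[(4-iodopent-3-en-1-yl)oxy]dimethylsilane
Product: 7 (Z)-4-iodopent-3-en-1-ol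
Conditions: CSA (cat.), MeOH, 0 °C → rt
Reagents that add atoms: none
Why: Acid-catalysed methanolysis cleaves a primary TBS ether under conditions to which the alkenyl iodide is inert.

Step 3
Reactants: 7 (Z)-4-iodopent-3-en-1-ol
Product: 8 (Z)-4-iodopent-3-enal
Conditions: Dess–Martin periodinane, NaHCO3, CH2Cl2, 0 °C; short silica plug, taken up in THF and used at once
Reagents that add atoms: none
Why: Dess–Martin oxidation runs under near-neutral, bicarbonate-buffered conditions, so the β,γ-unsaturated aldehyde should form without migration of the double bond into conjugation.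

Step 4
Reactants: 8 (Z)-4-iodopent-3-enal; 9 3-methylbuta-1,2-diene; 10 bis(pinacolato)diboron
Product: 12 (4R,6Z)-7-iodo-3,3-dimethyl-2-(4,4,5,5-tetramethyl-1,3,2-dioxaborolan-2-yl)octa-1,6-dien-4-ol, via O-boryl ether 11 (not isolated)
Conditions: CuCl (5 mol %), DTBM-SEGPHOS (5.5 mol %), NaOt-Bu (20 mol %), 9 (1.5 equiv), 10 (1.1 equiv), THF, 22 °C, slow addition of 8; aq. NH4Cl work-up
Reagents that add atoms: none
Why: A bisphosphine–copper boryl, formed from the copper alkoxide and 10, adds across the unsubstituted C=C of allene 9 with boron on the central carbon, and the resulting 2-boryl allylcopper transfers its dimethyl-substituted γ-carbon to the aldehyde through a six-membered chair transition state, after which the copper alkoxide is borylated by 10 to give 11 and regenerate the copper boryl. The closest known reaction type is the copper-catalysed enantioselective borylative coupling of 1,1-disubstituted allenes with aldehydes and B2pin2. No ring is closed; the step forms C1–C6 and C5–B and leaves C7 as the methylene of the alkenyl boronate. The one new stereocentre (C1, 4R in 12) is controlled by the chiral bisphosphine on copper, which selects the aldehyde face in the chair transition state. The step needs γ-selective allyl transfer, which the closed SE2′ transition state secures, and chemoselective copper–boryl addition to the allene rather than to the aldehyde or the alkenyl iodide, which the much faster allene insertion at 22 °C and the slow addition of freshly made 8 should secure.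

Step 5
Reactants: 12 (4R,6Z)-7-iodo-3,3-dimethyl-2-(4,4,5,5-tetramethyl-1,3,2-dioxaborolan-2-yl)octa-1,6-dien-4-ol; 13 (2R)-2-methylbutanoic acid
Product: 14 (4R,6Z)-7-iodo-3,3-dimethyl-2-(4,4,5,5-tetramethyl-1,3,2-dioxaborolan-2-yl)octa-1,6-dien-4-yl (2R)-2-methylbutanoate
Conditions: DCC, DMAP, CH2Cl2, 0 °C → rt
Reagents that add atoms: none
Why: Steglich esterification via the DMAP-derived acylpyridinium acylates the hindered secondary alcohol, and a simple α-alkyl acid should not epimerise under these conditions, so the ester's 2R centre comes unchanged from 13 and the final acyl group doubles as protection of the C1 oxygen.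

Step 6
Reactants: 14 (4R,6Z)-7-iodo-3,3-dimethyl-2-(4,4,5,5-tetramethyl-1,3,2-dioxaborolan-2-yl)octa-1,6-dien-4-yl (2R)-2-methylbutanoate
Product: 15 (1R)-4,6,6-trimethyl-5-methylidenecyclohex-3-en-1-yl (2R)-2-methylbutanoate
Conditions: PdCl2(dppf)·CH2Cl2 (10 mol %), K3PO4, THF/H2O (10:1), degassed, 0.01 M, 60 °C
Reagents that add atoms: none
Why: Intramolecular Suzuki–Miyaura coupling, in which oxidative addition into the Z-alkenyl iodide places palladium cis to the tether, the alkenyl boronate transmetalates under aqueous phosphate and reductive elimination closes the six-membered ring at C4–C5 as the exocyclic 1,3-diene, with the hindered ester and C1 untouched.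

Step 7
Reactants: 15 (1R)-4,6,6-trimethyl-5-methylidenecyclohex-3-en-1-yl (2R)-2-methylbutanoate
Product: 17 (1R,5S)-5-(hydroxymethyl)-4,6,6-trimethylcyclohex-3-en-1-yl (2R)-2-methylbutanoate, via B-alkyl-9-BBN adduct 16 (not isolated)
Conditions: 9-BBN (1.5 equiv), THF, 0 °C → rt; then NaBO3·4H2O, THF/H2O, rt
Reagents that add atoms: 9-borabicyclo[3.3.1]nonane, B1C2CCCC1CCC2 (boron and bicycle remain only in 16); sodium perborate, [Na+].[O-]OB=O (hydroxyl oxygen of 17)
Why: Hydroboration–oxidation, in which 9-BBN adds only to the less hindered 1,1-disubstituted exocyclic alkene with boron on C7 and should deliver hydrogen to C5 from the face opposite the acyloxy group (with C1–O equatorial, the pseudoaxial C6 methyl shields the acyloxy face), so that C7 ends up cis to the C1 oxygen (5S), while perborate oxidation proceeds with retention and spares the ester.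

Step 8
Reactants: 17 (1R,5S)-5-(hydroxymethyl)-4,6,6-trimethylcyclohex-3-en-1-yl (2R)-2-methylbutanoate; 18 umbelliferone (7-hydroxy-2H-chromen-2-one)
Product: 19 (1R,5S)-4,6,6-trimethyl-5-{[(2-oxo-2H-chromen-7-yl)oxy]methyl}cyclohex-3-en-1-yl (2R)-2-methylbutanoate
Conditions: PPh3, DIAD, THF, 0 °C → rt
Reagents that add atoms: none
Why: Mitsunobu etherification activates the primary alcohol as its alkoxyphosphonium salt for displacement by the acidic phenol of umbelliferone, at a carbon that is not a stereocentre and under neutral conditions that leave the ester, the coumarin lactone and both ring stereocentres intact.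

**Compound list**

1 | 3-[(tert-butyldimethylsilyl)oxy]propanal | CC(C)(C)[Si](C)(C)OCCC=O | starting material
2 | ethyltriphenylphosphonium iodide | CC[P+](c1ccccc1)(c1ccccc1)c1ccccc1.[I-] | starting material
3 | ethylidenetriphenylphosphorane | CC=P(c1ccccc1)(c1ccccc1)c1ccccc1 | intermediate
4 | (1-iodoethyl)triphenylphosphonium iodide | CC(I)[P+](c1ccccc1)(c1ccccc1)c1ccccc1.[I-] | intermediate
5 | (1-iodoethylidene)triphenylphosphorane | CC(I)=P(c1ccccc1)(c1ccccc1)c1ccccc1 | intermediate
6 | (Z)-tert-butyl[(4-iodopent-3-en-1-yl)oxy]dimethylsilane | C/C(I)=C/CCO[Si](C)(C)C(C)(C)C | intermediate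
7 | (Z)-4-iodopent-3-en-1-ol | C/C(I)=C/CCO | intermediate
8 | (Z)-4-iodopent-3-enal | C/C(I)=C/CC=O | intermediate
9 | 3-methylbuta-1,2-diene | CC(C)=C=C | starting material
10 | bis(pinacolato)diboron | CC1(C)OB(OC1(C)C)B1OC(C)(C)C(C)(C)O1 | starting material
11 | 2-{[(4R,6Z)-7-iodo-3,3-dimethyl-2-(4,4,5,5-tetramethyl-1,3,2-dioxaborolan-2-yl)octa-1,6-dien-4-yl]oxy}-4,4,5,5-tetramethyl-1,3,2-dioxaborolane | C/C(I)=C/C[C@@H](OB1OC(C)(C)C(C)(C)O1)C(C)(C)C(=C)B1OC(C)(C)C(C)(C)O1 | intermediate
12 | (4R,6Z)-7-iodo-3,3-dimethyl-2-(4,4,5,5-tetramethyl-1,3,2-dioxaborolan-2-yl)octa-1,6-dien-4-ol | C/C(I)=C/C[C@@H](O)C(C)(C)C(=C)B1OC(C)(C)C(C)(C)O1 | intermediate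
13 | (2R)-2-methylbutanoic acid | CC[C@@H](C)C(=O)O | starting material
14 | (4R,6Z)-7-iodo-3,3-dimethyl-2-(4,4,5,5-tetramethyl-1,3,2-dioxaborolan-2-yl)octa-1,6-dien-4-yl (2R)-2-methylbutanoate | C/C(I)=C/C[C@@H](OC(=O)[C@H](C)CC)C(C)(C)C(=C)B1OC(C)(C)C(C)(C)O1 | intermediate
15 | (1R)-4,6,6-trimethyl-5-methylidenecyclohex-3-en-1-yl (2R)-2-methylbutanoate | CC[C@@H](C)C(=O)O[C@@H]1CC=C(C)C(=C)C1(C)C | intermediate
16 | (1R,5S)-5-[(9-borabicyclo[3.3.1]nonan-9-yl)methyl]-4,6,6-trimethylcyclohex-3-en-1-yl (2R)-2-methylbutanoate | CC[C@@H](C)C(=O)O[C@@H]1CC=C(C)[C@H](CB2C3CCCC2CCC3)C1(C)C | intermediate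
17 | (1R,5S)-5-(hydroxymethyl)-4,6,6-trimethylcyclohex-3-en-1-yl (2R)-2-methylbutanoate | CC[C@@H](C)C(=O)O[C@@H]1CC=C(C)[C@H](CO)C1(C)C | intermediate
18 | umbelliferone (7-hydroxy-2H-chromen-2-one) | O=c1ccc2ccc(O)cc2o1 | starting material
19 | (1R,5S)-4,6,6-trimethyl-5-{[(2-oxo-2H-chromen-7-yl)oxy]methyl}cyclohex-3-en-1-yl (2R)-2-methylbutanoate | CC[C@@H](C)C(=O)O[C@@H]1CC=C(C)[C@H](COc2ccc3ccc(=O)oc3c2)C1(C)C | target

Total step count: 8. Longest linear sequence: 8 steps (1 → 6 → 7 → 8 → 12 → 14 → 15 → 17 → 19).

**Steps most likely to fail**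

Step 4. The copper alkoxide and copper boryl in the medium may enolise the β,γ-unsaturated aldehyde or move its double bond into conjugation, the copper boryl may attack the alkenyl iodide, or face selection may be poor with this small aliphatic aldehyde. The fallback separates the boron–allene union from the carbonyl addition and removes copper and base from the C–C bond-forming event. Setting out from 9 and 10, platinum(0)-catalysed diboration (Pt(PPh3)4, toluene, 80 °C) across the unsubstituted C=C should give 2,2'-(3-methylbut-2-ene-1,2-diyl)bis(4,4,5,5-tetramethyl-1,3,2-dioxaborolane) F1. This 2-boryl allylboronate would then add to freshly made 8 through its dimethyl terminus in a chiral-phosphoric-acid-catalysed allylboration (TRIP-type acid, toluene, −30 °C), a closed transition state that forms the same C1–C6 bond with C5–B already in place. Aqueous work-up of borate 11 returns the route at 12.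

Step 7. Facial discrimination at the exocyclic alkene may be poor if the acyloxy group is too small to bias the approach, and partial acyl shift to the new primary hydroxyl may occur during oxidation. The fallback carries the C1 oxygen as a bulkier silyl ether that cannot migrate and whose size can be raised, and moves the esterification to the end. It sets out from 12 and proceeds as follows:
- Silylation with TBSOTf/2,6-lutidine (CH2Cl2, −78 → 0 °C) should give tert-butyl{[(4R,6Z)-7-iodo-3,3-dimethyl-2-(4,4,5,5-tetramethyl-1,3,2-dioxaborolan-2-yl)octa-1,6-dien-4-yl]oxy}dimethylsilane F2.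
- Intramolecular Suzuki–Miyaura coupling (PdCl2(dppf), K3PO4, THF/H2O, 60 °C) would close the ring to tert-butyldimethyl{[(1R)-4,6,6-trimethyl-5-methylidenecyclohex-3-en-1-yl]oxy}silane F3.
- 9-BBN in THF should add anti to the silyloxy face to give 9-{[(1S,5R)-5-[(tert-butyldimethylsilyl)oxy]-2,6,6-trimethylcyclohex-2-en-1-yl]methyl}-9-borabicyclo[3.3.1]nonane F4.
- Oxidation with NaOH/H2O2 would give [(1S,5R)-5-[(tert-butyldimethylsilyl)oxy]-2,6,6-trimethylcyclohex-2-en-1-yl]methanol F5, at which stage C5 epimers can be separated.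
- Mitsunobu reaction with 18 (PPh3, DIAD, THF) would give 7-{[(1S,5R)-5-[(tert-butyldimethylsilyl)oxy]-2,6,6-trimethylcyclohex-2-en-1-yl]methoxy}-2H-chromen-2-one F6.
- HF·pyridine in THF would free 7-{[(1S,5R)-5-hydroxy-2,6,6-trimethylcyclohex-2-en-1-yl]methoxy}-2H-chromen-2-one F7.
- Steglich esterification with 13 (DCC, DMAP, CH2Cl2) returns the route at 19.

Step 6. Transmetalation of the alkenyl boronate flanked by the quaternary carbon may be slow, so that protodeboronation or intermolecular coupling takes over. The fallback changes the boron partner from the neutral pinacol ester to a tetracoordinate salt that resists protodeboronation and releases the active boron species slowly. Setting out from 14, KHF2 in aqueous methanol should give potassium trifluoro[(4R,6Z)-7-iodo-3,3-dimethyl-4-{[(2R)-2-methylbutanoyl]oxy}octa-1,6-dien-2-yl]borate F8. Its cyclisation under trifluoroborate Suzuki–Miyaura conditions (PdCl2(dppf), K2CO3, i-PrOH/H2O, 80 °C, high dilution) returns the route at 15.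

**Further compounds**

F1 | step 4 | 2,2'-(3-methylbut-2-ene-1,2-diyl)bis(4,4,5,5-tetramethyl-1,3,2-dioxaborolane) | CC(C)=C(CB1OC(C)(C)C(C)(C)O1)B1OC(C)(C)C(C)(C)O1
F2 | step 7 | tert-butyl{[(4R,6Z)-7-iodo-3,3-dimethyl-2-(4,4,5,5-tetramethyl-1,3,2-dioxaborolan-2-yl)octa-1,6-dien-4-yl]oxy}dimethylsilane | C/C(I)=C/C[C@@H](O[Si](C)(C)C(C)(C)C)C(C)(C)C(=C)B1OC(C)(C)C(C)(C)O1
F3 | step 7 | tert-butyldimethyl{[(1R)-4,6,6-trimethyl-5-methylidenecyclohex-3-en-1-yl]oxy}silane | CC(C)(C)[Si](C)(C)O[C@@H]1CC=C(C)C(=C)C1(C)C
F4 | step 7 | 9-{[(1S,5R)-5-[(tert-butyldimethylsilyl)oxy]-2,6,6-trimethylcyclohex-2-en-1-yl]methyl}-9-borabicyclo[3.3.1]nonane | CC(C)(C)[Si](C)(C)O[C@@H]1CC=C(C)[C@H](CB2C3CCCC2CCC3)C1(C)C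
F5 | step 7 | [(1S,5R)-5-[(tert-butyldimethylsilyl)oxy]-2,6,6-trimethylcyclohex-2-en-1-yl]methanol | CC(C)(C)[Si](C)(C)O[C@@H]1CC=C(C)[C@H](CO)C1(C)C
F6 | step 7 | 7-{[(1S,5R)-5-[(tert-butyldimethylsilyl)oxy]-2,6,6-trimethylcyclohex-2-en-1-yl]methoxy}-2H-chromen-2-one | CC(C)(C)[Si](C)(C)O[C@@H]1CC=C(C)[C@H](COc2ccc3ccc(=O)oc3c2)C1(C)C
F7 | step 7 | 7-{[(1S,5R)-5-hydroxy-2,6,6-trimethylcyclohex-2-en-1-yl]methoxy}-2H-chromen-2-one | O[C@@H]1CC=C(C)[C@H](COc2ccc3ccc(=O)oc3c2)C1(C)C
F8 | step 6 | potassium trifluoro[(4R,6Z)-7-iodo-3,3-dimethyl-4-{[(2R)-2-methylbutanoyl]oxy}octa-1,6-dien-2-yl]borate | C/C(I)=C/C[C@@H](OC(=O)[C@H](C)CC)C(C)(C)C(=C)[B-](F)(F)F.[K+]
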